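**Retrosynthetic overview**

1. Target ⇒ (hydrogenolysis of eight benzyl ethers, Algar–Flynn–Oyamada oxidation, Claisen–Schmidt condensation) an aldehyde on the pyrogallol ring plus 4-(benzyloxy)-2-hydroxyacetophenone; the aldehyde comes from an aryl bromide, so the flavonol pyranone is the last ring made.
2. Flavan pyran ring (ring C): O1–C2 is cut; the ring A phenol closes onto a C2 benzylic cation released from the C2 methyl ether of a 1,1,3-triarylpropane that already holds C3 and C4.
3. C4–pyrogallol-ring bond: 1,4-addition of the 2-bromoaryl Grignard reagent to the ring A ortho-quinone methide (basic, so the C2 methyl ether is untouched); C4–ring A bond: addition of doubly lithiated 5-(benzyloxy)-2-bromophenol to an aldehyde, which fixes the ring A regiochemistry.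
4. Feature: the catechol ring with C2, C3 (the carbinol) and C4 of the flavan is the aryl group, CH2, CH(OH) and carboxyl carbon of (R)-danshensu; C2 is oxygenated with DDQ/MeOH and C3 is carried through unchanged.
5. Ring order: pyran ring of the flavan (step 11), then the pyranone of the flavonol (step 14).

Key step: step 11

Assumption: the bromophenol that supplies ring A in step 5 is taken as a catalogue compound; one ortho-bromination of 3-(benzyloxy)phenol would otherwise supply it.
Remark: in the Why lines the chain atoms carry flavan numbers (O1, C2, C3, C4; ring A is the benzo ring of the flavan, ring C its pyran ring); the trioxygenated ring is called the pyrogallol ring.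

**Route**

Step 1
Reactants: 1 sodium danshensu
Product: 2 benzyl (2R)-3-[3,4-bis(benzyloxy)phenyl]-2-hydroxypropanoate
Conditions: BnBr (3.5 equiv), K2CO3, DMF, N2, rt
Reagents that add atoms: benzyl bromide, BrCc1ccccc1
Why: Williamson O-alkylation of both phenols and SN2 esterification of the carboxylate under carbonate, which is too weak to alkylate the secondary alcohol or to epimerise the α-carbon, should give the tribenzyl compound with the (R) centre intact.

Step 2
Reactants: 2 benzyl (2R)-3-[3,4-bis(benzyloxy)phenyl]-2-hydroxypropanoate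
Product: 3 benzyl (2R)-2-(benzyloxy)-3-[3,4-bis(benzyloxy)phenyl]propanoate
Conditions: BnBr, Ag2O, 4 Å MS, CH2Cl2, rt, dark
Reagents that add atoms: benzyl bromide, BrCc1ccccc1
Why: Ag2O-promoted O-benzylation (Williamson-type alkylation assisted by halide abstraction) etherifies the α-hydroxy ester without a free alkoxide base, so the future C3 keeps its configuration.

Step 3
Reactants: 3 benzyl (2R)-2-(benzyloxy)-3-[3,4-bis(benzyloxy)phenyl]propanoate
Product: 4 benzyl (2R)-2-(benzyloxy)-3-[3,4-bis(benzyloxy)phenyl]-3-methoxypropanoate (both epimers at the methoxy carbon)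
Conditions: DDQ (1.3 equiv), CH2Cl2–MeOH 4:1, 0 °C → rt
Reagents that add atoms: methanol, CO
Why: DDQ abstracts hydride from the benzylic CH2 para to the 4-benzyloxy group (benzylic C–H oxidation through a para-quinone-methide-type cation) and methanol captures the cation; the future C2 forms as both epimers, which is of no consequence because this carbon is ionised again in the key step, and the future C3 is not involved.

Step 4
Reactants: 4 benzyl (2R)-2-(benzyloxy)-3-[3,4-bis(benzyloxy)phenyl]-3-methoxypropanoate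
Product: 5 (2R)-2-(benzyloxy)-3-[3,4-bis(benzyloxy)phenyl]-3-methoxypropanal
Conditions: iBu2AlH (1.1 equiv), CH2Cl2, −78 °C
Reagents that add atoms: none
Why: partial ester reduction by iBu2AlH at low temperature stops at the aluminium hemiacetal, which the α- and β-alkoxy groups chelate, and the aldehyde is released only on work-up and used at once, so the future C3 is not epimerised and methanol is not eliminated.

Step 5
Reactants: 5 (2R)-2-(benzyloxy)-3-[3,4-bis(benzyloxy)phenyl]-3-methoxypropanal; 6 5-(benzyloxy)-2-bromophenol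
Product: 8 (2S)-1-[4-(benzyloxy)-2-hydroxyphenyl]-2-(benzyloxy)-3-[3,4-bis(benzyloxy)phenyl]-3-methoxypropan-1-ol (C1/C3 epimers), via lithium 5-(benzyloxy)-2-lithiophenolate 7 (not isolated)
Conditions: 6 (1.3 equiv), n-BuLi (2 equiv per 6), Et2O–THF, −78 → 0 °C; then 5, −78 °C; H2O
Reagents that add atoms: none
Why: O–H deprotonation followed by Br/Li exchange gives the ortho-lithiated phenolate 7, which adds to the aldehyde (1,2-addition) and so places C4 on ring A para to the benzyloxy group and ortho to the phenol oxygen without any electrophilic substitution; the carbinol centre forms as a mixture and becomes sp2 in step 10.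

Step 6
Reactants: 8 (2S)-1-[4-(benzyloxy)-2-hydroxyphenyl]-2-(benzyloxy)-3-[3,4-bis(benzyloxy)phenyl]-3-methoxypropan-1-ol
Product: 9 tert-butyl 5-(benzyloxy)-2-[(2S)-2-(benzyloxy)-3-[3,4-bis(benzyloxy)phenyl]-1-hydroxy-3-methoxypropyl]phenyl carbonate
Conditions: Boc2O (1.05 equiv), iPr2NEt, DMAP (cat.), CH2Cl2, 0 °C
Reagents that add atoms: di-tert-butyl dicarbonate, CC(C)(C)OC(=O)OC(=O)OC(C)(C)C
Why: Boc2O with DMAP acylates the acidic, unhindered phenol in preference to the hindered secondary benzylic alcohol (chemoselective carbonate formation), which gives the ortho-quinone methide precursor.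

Step 7
Reactants: 10 5-bromo-1,2,3-trimethoxybenzene
Product: 11 5-bromobenzene-1,2,3-triol
Conditions: BBr3, CH2Cl2, −78 °C → rt; H2O
Reagents that add atoms: none
Why: BBr3 cleaves the three aryl methyl ethers (Lewis-acid ether cleavage) at this early stage, because methyl ethers could not be removed at the end without destroying the flavan whereas benzyl ethers can.

Step 8
Reactants: 11 5-bromobenzene-1,2,3-triol
Product: 12 5-bromo-1,2,3-tris(benzyloxy)benzene
Conditions: BnBr (3.5 equiv), K2CO3, DMF, N2, 60 °C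
Reagents that add atoms: benzyl bromide, BrCc1ccccc1
Why: Williamson benzylation of the three phenols under carbonate, with air excluded to protect the pyrogallol.

Step 9
Reactants: 12 5-bromo-1,2,3-tris(benzyloxy)benzene
Product: 13 1-bromo-2-iodo-3,4,5-tris(benzyloxy)benzene
Conditions: N-iodosuccinimide (1.05 equiv), CF3CO2H (cat.), MeCN, rt
Reagents that add atoms: N-iodosuccinimide, O=C1CCC(=O)N1I
Why: electrophilic aromatic iodination can only occur at one of the two equivalent free positions (ortho and para to benzyloxy groups), which places iodine next to bromine; the phenyl rings of the benzyl groups are not activated.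

Step 10
Reactants: 9 tert-butyl aryl carbonate; 13 1-bromo-2-iodo-3,4,5-tris(benzyloxy)benzene
Product: 16 (1S,2S)-1-[4-(benzyloxy)-2-hydroxyphenyl]-2-(benzyloxy)-1-[6-bromo-2,3,4-tris(benzyloxy)phenyl]-3-[3,4-bis(benzyloxy)phenyl]-3-methoxypropane (both C3 epimers), via arylmagnesium chloride 14 (not isolated), via ortho-quinone methide 15 (not isolated)
Conditions: 13 (1.6 equiv), iPrMgCl·LiCl (1.5 equiv), THF, −40 °C; 9, MeMgCl (1.0 equiv), toluene, −78 °C; then 14, −78 → −20 °C
Reagents that add atoms: none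
Why: iodine/magnesium exchange (faster than bromine/magnesium exchange) gives 14 with the ortho-bromine intact at low temperature, the magnesium alkoxide of 9 takes over the Boc group and expels tert-butyl carbonate to give ortho-quinone methide 15, and 14 adds to it in a 1,4-addition that restores the ring A phenol under basic conditions that cannot ionise the C2 methyl ether; at the new C4 centre, A1,3 strain keeps the C3–H bond in the plane of the quinone methide, so the aryl group, held on magnesium by the benzyloxy oxygen and kept away from the branched C2 carbon, should enter on the benzyloxy face and give the 3,4-anti (1S) isomer, the minor epimer being removed by chromatography.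

Step 11
Reactants: 16 triarylpropane with C2 methyl ether and free ring A phenol
Product: 18 (2R,3S,4S)-3,7-bis(benzyloxy)-2-[3,4-bis(benzyloxy)phenyl]-4-[6-bromo-2,3,4-tris(benzyloxy)phenyl]chromane, via C2 benzylic cation 17 (not isolated)
Conditions: BF3·OEt2 (0.5 equiv), 4 Å MS, CH2Cl2, −40 → 0 °C
Reagents that add atoms: none
Why: BF3 (and the acid BF3·MeOH formed from the released methanol) ionises the C2 methyl ether of either epimer of 16 to the same planar benzylic cation 17, a para-benzyloxy-stabilised ion of para-quinone-methide type, and the ring A phenol oxygen adds to it to form O1–C2. The closest known reaction type is the acid-mediated cyclisation of 1,3-diarylpropan-2-ol derivatives with a benzylic leaving group to flavan-3-ols. Ring C closes in the 6-exo-trig mode, the phenol oxygen attacking the exocyclic cationic carbon through a chair-like transition state. The new C2 centre is controlled by the two fixed centres C3 (from danshensu) and C4 (from step 10): in the chair the C2 aryl group, the C3 benzyloxy group and the C4 aryl group are all equatorial, which is the 2,3-trans-3,4-trans (2R,3S,4S) flavan, and any 2,3-cis isomer can re-ionise at its C2–O1 bond under the same acid and drain into this isomer. The step needs O-capture by the phenol to win over a hydride shift from C3, over attack by the ortho benzyl ether oxygen of the pyrogallol ring and over Friedel–Crafts attack of ring A carbon C5; the free phenol is the only unhindered hydroxyl placed for a six-membered closure, C5 is meta to both ring A oxygens, and the low temperature and substoichiometric Lewis acid spare the benzyl ethers.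

Step 12
Reactants: 18 bromoaryl flavan
Product: 20 3,4,5-tris(benzyloxy)-2-[(2R,3S,4S)-3,7-bis(benzyloxy)-2-[3,4-bis(benzyloxy)phenyl]chroman-4-yl]benzaldehyde, via aryllithium 19 (not isolated)
Conditions: n-BuLi (1.1 equiv), THF, −78 °C; DMF, −78 → 0 °C; H2O
Reagents that add atoms: N,N-dimethylformamide, CN(C)C=O
Why: bromine/lithium exchange at −78 °C is faster than any attack on the benzyl ethers, and formylation of aryllithium 19 with DMF puts the aldehyde carbon where C2 of the flavonol will be; no stereocentre is touched.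

Step 13
Reactants: 20 aryl aldehyde; 21 1-[4-(benzyloxy)-2-hydroxyphenyl]ethan-1-one
Product: 22 (E)-2'-hydroxychalcone
Conditions: 21 (1.2 equiv), KOH, EtOH–THF, rt → 40 °C
Reagents that add atoms: none
Why: Claisen–Schmidt condensation of the non-enolisable aldehyde with the acetophenone enolate, followed by E1cB dehydration, should give the (E)-enone; benzyl ethers and the flavan are stable to hydroxide.

Step 14
Reactants: 22 (E)-2'-hydroxychalcone
Product: 23 octabenzyl flavonol
Conditions: H2O2 (30% aq.), NaOH, MeOH–THF, 0 °C → rt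
Reagents that add atoms: hydrogen peroxide, OO
Why: Algar–Flynn–Oyamada reaction, in which alkaline H2O2 epoxidises the enone, the 2'-phenoxide opens the epoxide at the β-carbon and the dihydroflavonol is oxidised on to the flavonol; the absence of a 6'-substituent on the acetophenone ring favours the flavonol over the aurone.

Step 15
Reactants: 23 octabenzyl flavonol
Product: 24 target CNP0381334.2
Conditions: H2 (1 atm), Pd(OH)2/C, THF–MeOH, rt
Reagents that add atoms: none
Why: hydrogenolysis removes all eight benzyl ethers (seven aryl, one alkyl) under neutral conditions in which the flavonol enone, the C2–O1 bond and the three stereocentres should not be touched, as in the deprotection of benzylated flavan-3-ols and flavonols.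

**Compound list**

1 | sodium (2R)-3-(3,4-dihydroxyphenyl)-2-hydroxypropanoate (sodium danshensu) | O[C@H](Cc1ccc(O)c(O)c1)C(=O)[O-].[Na+] | starting material
2 | benzyl (2R)-3-[3,4-bis(benzyloxy)phenyl]-2-hydroxypropanoate | O[C@H](Cc1ccc(OCc2ccccc2)c(OCc2ccccc2)c1)C(=O)OCc1ccccc1 | intermediate
3 | benzyl (2R)-2-(benzyloxy)-3-[3,4-bis(benzyloxy)phenyl]propanoate | c1ccccc1CO[C@H](Cc1ccc(OCc2ccccc2)c(OCc2ccccc2)c1)C(=O)OCc1ccccc1 | intermediate
4 | benzyl (2R)-2-(benzyloxy)-3-[3,4-bis(benzyloxy)phenyl]-3-methoxypropanoate, both C3 epimers | c1ccccc1CO[C@H](C(OC)c1ccc(OCc2ccccc2)c(OCc2ccccc2)c1)C(=O)OCc1ccccc1 | intermediate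
5 | (2R)-2-(benzyloxy)-3-[3,4-bis(benzyloxy)phenyl]-3-methoxypropanal, both C3 epimers | c1ccccc1CO[C@H](C(OC)c1ccc(OCc2ccccc2)c(OCc2ccccc2)c1)C=O | intermediate
6 | 5-(benzyloxy)-2-bromophenol | Oc1cc(OCc2ccccc2)ccc1Br | starting material
7 | lithium 5-(benzyloxy)-2-lithiophenolate | [Li]Oc1cc(OCc2ccccc2)ccc1[Li] | intermediate (not isolated)
8 | (2S)-1-[4-(benzyloxy)-2-hydroxyphenyl]-2-(benzyloxy)-3-[3,4-bis(benzyloxy)phenyl]-3-methoxypropan-1-ol, epimers at C1 and C3 | OC(c1ccc(OCc2ccccc2)cc1O)[C@H](OCc1ccccc1)C(OC)c1ccc(OCc2ccccc2)c(OCc2ccccc2)c1 | intermediate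
9 | tert-butyl 5-(benzyloxy)-2-[(2S)-2-(benzyloxy)-3-[3,4-bis(benzyloxy)phenyl]-1-hydroxy-3-methoxypropyl]phenyl carbonate, epimers at C1 and C3 of the propyl chain | OC(c1ccc(OCc2ccccc2)cc1OC(=O)OC(C)(C)C)[C@H](OCc1ccccc1)C(OC)c1ccc(OCc2ccccc2)c(OCc2ccccc2)c1 | intermediate
10 | 5-bromo-1,2,3-trimethoxybenzene | COc1cc(Br)cc(OC)c1OC | starting material
11 | 5-bromobenzene-1,2,3-triol | Oc1cc(Br)cc(O)c1O | intermediate
12 | 5-bromo-1,2,3-tris(benzyloxy)benzene | Brc1cc(OCc2ccccc2)c(OCc2ccccc2)c(OCc2ccccc2)c1 | intermediate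
13 | 1-bromo-2-iodo-3,4,5-tris(benzyloxy)benzene | Brc1cc(OCc2ccccc2)c(OCc2ccccc2)c(OCc2ccccc2)c1I | intermediate
14 | [6-bromo-2,3,4-tris(benzyloxy)phenyl]magnesium chloride | Brc1cc(OCc2ccccc2)c(OCc2ccccc2)c(OCc2ccccc2)c1[Mg]Cl | intermediate (not isolated)
15 | 3-(benzyloxy)-6-[(2S)-2-(benzyloxy)-3-[3,4-bis(benzyloxy)phenyl]-3-methoxypropylidene]cyclohexa-2,4-dien-1-one (ortho-quinone methide of ring A) | O=C1C=C(OCc2ccccc2)C=CC1=C[C@H](OCc1ccccc1)C(OC)c1ccc(OCc2ccccc2)c(OCc2ccccc2)c1 | intermediate (not isolated)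
16 | (1S,2S)-1-[4-(benzyloxy)-2-hydroxyphenyl]-2-(benzyloxy)-1-[6-bromo-2,3,4-tris(benzyloxy)phenyl]-3-[3,4-bis(benzyloxy)phenyl]-3-methoxypropane, both C3 epimers | Brc1cc(OCc2ccccc2)c(OCc2ccccc2)c(OCc2ccccc2)c1[C@H](c1ccc(OCc2ccccc2)cc1O)[C@H](OCc1ccccc1)C(OC)c1ccc(OCc2ccccc2)c(OCc2ccccc2)c1 | intermediate
17 | benzylic cation at the former methoxy carbon of 16 (para-benzyloxybenzyl cation, para-quinone-methide type) | Brc1cc(OCc2ccccc2)c(OCc2ccccc2)c(OCc2ccccc2)c1[C@H](c1ccc(OCc2ccccc2)cc1O)[C@H](OCc1ccccc1)[CH+]c1ccc(OCc2ccccc2)c(OCc2ccccc2)c1 | intermediate (not isolated)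
18 | (2R,3S,4S)-3,7-bis(benzyloxy)-2-[3,4-bis(benzyloxy)phenyl]-4-[6-bromo-2,3,4-tris(benzyloxy)phenyl]chromane | Brc1cc(OCc2ccccc2)c(OCc2ccccc2)c(OCc2ccccc2)c1[C@@H]1c2ccc(OCc3ccccc3)cc2O[C@H](c2ccc(OCc3ccccc3)c(OCc3ccccc3)c2)[C@H]1OCc1ccccc1 | intermediate
19 | aryllithium of 18 (lithium in place of bromine) | [Li]c1cc(OCc2ccccc2)c(OCc2ccccc2)c(OCc2ccccc2)c1[C@@H]1c2ccc(OCc3ccccc3)cc2O[C@H](c2ccc(OCc3ccccc3)c(OCc3ccccc3)c2)[C@H]1OCc1ccccc1 | intermediate (not isolated)
20 | 3,4,5-tris(benzyloxy)-2-[(2R,3S,4S)-3,7-bis(benzyloxy)-2-[3,4-bis(benzyloxy)phenyl]chroman-4-yl]benzaldehyde | O=Cc1cc(OCc2ccccc2)c(OCc2ccccc2)c(OCc2ccccc2)c1[C@@H]1c2ccc(OCc3ccccc3)cc2O[C@H](c2ccc(OCc3ccccc3)c(OCc3ccccc3)c2)[C@H]1OCc1ccccc1 | intermediate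
21 | 1-[4-(benzyloxy)-2-hydroxyphenyl]ethan-1-one | CC(=O)c1ccc(OCc2ccccc2)cc1O | starting material
22 | (E)-1-[4-(benzyloxy)-2-hydroxyphenyl]-3-{3,4,5-tris(benzyloxy)-2-[(2R,3S,4S)-3,7-bis(benzyloxy)-2-[3,4-bis(benzyloxy)phenyl]chroman-4-yl]phenyl}prop-2-en-1-one | O=C(c1ccc(OCc2ccccc2)cc1O)/C=C/c1cc(OCc2ccccc2)c(OCc2ccccc2)c(OCc2ccccc2)c1[C@@H]1c2ccc(OCc3ccccc3)cc2O[C@H](c2ccc(OCc3ccccc3)c(OCc3ccccc3)c2)[C@H]1OCc1ccccc1 | intermediate
23 | 7-(benzyloxy)-3-hydroxy-2-{3,4,5-tris(benzyloxy)-2-[(2R,3S,4S)-3,7-bis(benzyloxy)-2-[3,4-bis(benzyloxy)phenyl]chroman-4-yl]phenyl}-4H-chromen-4-one | O=c1c(O)c(-c2cc(OCc3ccccc3)c(OCc3ccccc3)c(OCc3ccccc3)c2[C@@H]2c3ccc(OCc4ccccc4)cc3O[C@H](c3ccc(OCc4ccccc4)c(OCc4ccccc4)c3)[C@H]2OCc2ccccc2)oc2cc(OCc3ccccc3)ccc12 | intermediate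
24 | 3,7-dihydroxy-2-{3,4,5-trihydroxy-2-[(2R,3S,4S)-2-(3,4-dihydroxyphenyl)-3,7-dihydroxychroman-4-yl]phenyl}-4H-chromen-4-one (CNP0381334.2) | O=c1c(O)c(-c2cc(O)c(O)c(O)c2[C@@H]2c3ccc(O)cc3O[C@H](c3ccc(O)c(O)c3)[C@H]2O)oc2cc(O)ccc12 | target

**Summary**

Total step count: 15. Longest linear sequence: 12 steps (1–6 and 10–15).

**Steps most likely to fail**

Step 10. The 1,4-addition of the doubly ortho-substituted aryl Grignard reagent may be slow enough for the quinone methide to tautomerise by loss of the C3 proton (which destroys the danshensu stereocentre), and facial selectivity at C4 may be poor or reversed.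

Step 11. The two aryl groups on C4 crowd the chair, so capture of the cation by the phenol may be slow; a hydride shift from C3 to the cation, Lewis-acid loss of benzyl ethers or incomplete equilibration of the 2,3-cis flavan may then take over. The fallback closes the pyran ring before the pyrogallol ring is present and lets the ring control C4. It sets out from diol 8 and comes back at 18. MnO2 in CH2Cl2 oxidises the benzylic alcohol of 8 to (2R)-1-[4-(benzyloxy)-2-hydroxyphenyl]-2-(benzyloxy)-3-[3,4-bis(benzyloxy)phenyl]-3-methoxypropan-1-one F1. BF3·OEt2 closes F1 to the trans-dihydroflavonol (2R,3R)-3,7-bis(benzyloxy)-2-[3,4-bis(benzyloxy)phenyl]chroman-4-one F2; a hydride shift towards a cation next to the carbonyl-bearing carbon is disfavoured and C4 is not yet crowded. NaBH4 gives (2R,3S)-3,7-bis(benzyloxy)-2-[3,4-bis(benzyloxy)phenyl]chroman-4-ol F3. Catalytic TMSOTf at −40 °C ionises F3 to the ring A-stabilised C4 cation, which arene 12 (in excess; its two free positions are equivalent) should attack anti to the 3-benzyloxy group to give 18. The weak point of this fallback is the modest nucleophilicity of 12.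

Step 3. The α-benzyloxy ester slows hydride abstraction, the cation may lose the acidic α-proton to give the α-benzyloxycinnamate (loss of the stereocentre), and the methyl ether may be oxidised further to the aryl ketone. The fallback moves the oxidation to the alcohol oxidation level, where there is no acidic α-proton and less deactivation. It sets out from 3 and comes back at 5. LiBH4 reduces 3 to (2R)-2-(benzyloxy)-3-[3,4-bis(benzyloxy)phenyl]propan-1-ol F4, and TBSCl with imidazole gives its tert-butyldimethylsilyl ether F5. DDQ in CH2Cl2–MeOH gives the benzylic methyl ether F6 as both epimers, Bu4NF frees (2S)-2-(benzyloxy)-3-[3,4-bis(benzyloxy)phenyl]-3-methoxypropan-1-ol F7, and a Swern oxidation gives 5.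

**Further compounds**

F1 | step 11 | (2R)-1-[4-(benzyloxy)-2-hydroxyphenyl]-2-(benzyloxy)-3-[3,4-bis(benzyloxy)phenyl]-3-methoxypropan-1-one, both C3 epimers | O=C(c1ccc(OCc2ccccc2)cc1O)[C@H](OCc1ccccc1)C(OC)c1ccc(OCc2ccccc2)c(OCc2ccccc2)c1
F2 | step 11 | (2R,3R)-3,7-bis(benzyloxy)-2-[3,4-bis(benzyloxy)phenyl]chroman-4-one | O=C1c2ccc(OCc3ccccc3)cc2O[C@H](c2ccc(OCc3ccccc3)c(OCc3ccccc3)c2)[C@H]1OCc1ccccc1
F3 | step 11 | (2R,3S)-3,7-bis(benzyloxy)-2-[3,4-bis(benzyloxy)phenyl]chroman-4-ol, C4 epimers | OC1c2ccc(OCc3ccccc3)cc2O[C@H](c2ccc(OCc3ccccc3)c(OCc3ccccc3)c2)[C@H]1OCc1ccccc1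
F4 | step 3 | (2R)-2-(benzyloxy)-3-[3,4-bis(benzyloxy)phenyl]propan-1-ol | c1ccccc1CO[C@H](Cc1ccc(OCc2ccccc2)c(OCc2ccccc2)c1)CO
F5 | step 3 | tert-butyl{[(2R)-2-(benzyloxy)-3-[3,4-bis(benzyloxy)phenyl]propyl]oxy}dimethylsilane | c1ccccc1CO[C@H](Cc1ccc(OCc2ccccc2)c(OCc2ccccc2)c1)CO[Si](C)(C)C(C)(C)C
F6 | step 3 | tert-butyl{[(2S)-2-(benzyloxy)-3-[3,4-bis(benzyloxy)phenyl]-3-methoxypropyl]oxy}dimethylsilane, both C3 epimers | c1ccccc1CO[C@H](C(OC)c1ccc(OCc2ccccc2)c(OCc2ccccc2)c1)CO[Si](C)(C)C(C)(C)C
F7 | step 3 | (2S)-2-(benzyloxy)-3-[3,4-bis(benzyloxy)phenyl]-3-methoxypropan-1-ol, both C3 epimers | c1ccccc1CO[C@H](C(OC)c1ccc(OCc2ccccc2)c(OCc2ccccc2)c1)CO
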